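**Strategy.** Both decalins derive from one iodide built on (R)-carvone, whose stereocentre (C5, labdane numbering) relays all others. Everything rests on a Lewis-acid Meinwald rearrangement of a trans-fused cycloheptene oxide: the ring bond from C3 migrates to the tertiary epoxide carbon C4, so the seven-membered ring contracts to ring A of the acid-bearing decalin and the quaternary centre C4 (β-CH3, α-CHO, later CO2H or CH2OH) is set with inversion in one operation. The precursor is an epoxy bicyclo[5.4.0]undecenone made by double alkylation of carvone, ring-closing metathesis and epoxidation. A catalyst-controlled Diels–Alder reaction of the C12–C15 diene with methyl vinyl ketone and two alkyl–alkenyl Negishi couplings assemble the dimer.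

Key step: step 5

Remark on numbering and configuration: labdane numbering is used for each decalin (C20 = 10β-methyl, C19 = 4β-methyl, C18 = 4α carbon, C17 = exocyclic CH2 on C8, C11 = CH2 on C9). Ca is the extra carbon between C3 and C4 of the seven-membered ring. 1′–6′ number the central cyclohexene (C1′ = C12, C6′ carries the alkenyl group); double primes mark the alcohol half. Read this way, the target has 4α-CO2H and 4α-CH2OH (4β-CH3), 5α-H, 9α-H, 10β-CH3 in both decalins and (1′S,6′S) in the cyclohexene. The two C10 epimers of compound 3 are used together, because step 2 erases that centre.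

Step 1
Reactants: 1 (R)-(−)-carvone
Product: 3 (5R,6S)-2,6-dimethyl-5-(prop-1-en-2-yl)cyclohex-2-en-1-one (trans-6-methylcarvone; the minor 6R epimer is carried along), via lithium dienolate of carvone 2 (not isolated)
Conditions: LiN(i-Pr)2, THF, −78 °C; MeI, −78 → 0 °C
Reagents that add atoms: iodomethane, CI
Why: Kinetic α′-deprotonation of the enone gives the cross-conjugated lithium dienolate, which is C-methylated at C10 (enolate alkylation); the configuration of the new centre is irrelevant.

Step 2
Reactants: 3 trans-6-methylcarvone; 4 5-iodopent-1-ene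
Product: 6 (5S,6S)-2,6-dimethyl-6-(pent-4-en-1-yl)-5-(prop-1-en-2-yl)cyclohex-2-en-1-one, via lithium dienolate of 6-methylcarvone 5 (not isolated)
Conditions: LiN(i-Pr)2, THF, −78 → 0 °C; DMPU, 4, −40 °C → rt
Reagents that add atoms: none
Why: Second enolate alkylation, in which the primary iodide should attack the fully substituted enolate anti to the neighbouring isopropenyl group, so that C10 carries CH3 cis and the pentenyl chain trans to C4.

Step 3
Reactants: 6 dialkylated carvone
Product: 7 trans-fused bicyclo[5.4.0]undecadienone (ring B: C9=O, C7=C8 with 8-CH3; seven-membered ring C10–C1–C2–C3–Ca=C4(CH3)–C5; 10β-CH3, 5α-H)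
Conditions: second-generation Grubbs catalyst RuCl2(=CHPh)(PCy3)(H2IMes) (5 mol %), toluene (5 mM), 80 °C
Reagents that add atoms: none
Why: Ring-closing metathesis joins the terminal alkene and the isopropenyl group with loss of ethene, the conjugated enone alkene being inert to the ruthenium carbene.

Step 4
Reactants: 7 bicyclic dienone
Product: 8 4α,Caα-epoxide of 7 (oxygen anti to the 10β-CH3)
Conditions: mCPBA, NaHCO3, CH2Cl2, 0 °C
Reagents that add atoms: meta-chloroperoxybenzoic acid, O=C(OO)c1cccc(Cl)c1
Why: Prilezhaev epoxidation selects the electron-rich trisubstituted alkene over the enone and should occur on the face away from the angular 10β-methyl group, which sets the epoxide configuration.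

Step 5
Reactants: 8 α-epoxide
Product: 9 keto aldehyde (trans-decalin; 4β-CH3, 4α-CHO, 5α-H, 10β-CH3; ring B C9=O, C7=C8 with 8-CH3)
Conditions: MeAl(OAr)2 (Ar = 4-bromo-2,6-di-tert-butylphenyl, 1.2 equiv), CH2Cl2, −78 → −20 °C
Reagents that add atoms: none
Why: The bulky aluminium phenoxide coordinates the epoxide oxygen and ionises the C4–O bond at the tertiary carbon while the ring bond Ca–C3 shifts to C4 on the face opposite the departing oxygen, so that the oxygen left on Ca becomes the aldehyde carbonyl. The closest known reaction type is the Meinwald (semipinacol) rearrangement of trisubstituted epoxides to α-quaternary aldehydes with ring contraction. No ring is closed by cyclisation: ring A results from the 1,2-shift, by which the seven-membered ring C10–C1–C2–C3–Ca–C4–C5 becomes the six-membered ring C10–C1–C2–C3–C4–C5 with Ca expelled as the formyl carbon. The only new stereocentre, C4, is controlled by the epoxide configuration, since migration occurs with inversion: the α-epoxide gives 4β-CH3 and 4α-CHO, and the α-epoxide was itself dictated by the 10β-methyl group that traces back to C5 of carvone. The step needs C–C migration to win over hydride shift (cycloheptanone) and over proton loss (allylic alcohol); this aluminium reagent is known to favour alkyl over hydride migration, the contraction relieves the strain of the trans-fused seven-membered ring, and the enone in ring B offers the Lewis acid nothing to ionise.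

Step 6
Reactants: 9 keto aldehyde
Product: 10 keto acid (4α-CO2H)
Conditions: NaClO2, NaH2PO4, 2-methylbut-2-ene, t-BuOH/H2O, rt
Reagents that add atoms: sodium chlorite, [Na+].[O-]Cl=O
Why: Pinnick oxidation converts the non-enolisable neopentyl aldehyde to the acid while the scavenger protects the enone from hypochlorous acid.

Step 7
Reactants: 10 keto acid
Product: 11 2-(trimethylsilyl)ethyl ester of 10
Conditions: Me3SiCH2CH2OH, PPh3, diisopropyl azodicarboxylate, THF, 0 °C → rt
Reagents that add atoms: 2-(trimethylsilyl)ethanol, C[Si](C)(C)CCO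
Why: In the Mitsunobu esterification the hindered carboxylate is the nucleophile at the activated primary alcohol, so shielding of the C4 carbonyl does not hinder ester formation.

Step 8
Reactants: 11 keto ester
Product: 13 enol triflate C9(OTf)=C8(CH3), via lithium enolate of the reduced enone 12 (not isolated)
Conditions: LiBH(s-Bu)3 (1.1 equiv), THF, −78 °C; PhNTf2, −78 → 0 °C
Reagents that add atoms: N-phenylbis(trifluoromethanesulfonimide), O=S(=O)(N(c1ccccc1)S(=O)(=O)C(F)(F)F)C(F)(F)F
Why: Conjugate hydride reduction of the β-unsubstituted enone gives a single enolate (C10 is quaternary), which is O-triflated; the hindered ester should be inert at −78 °C.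

Step 9
Reactants: 13 enol triflate
Product: 14 α,β-unsaturated acid (CO2H = C11 on C9=C8)
Conditions: Pd(OAc)2 (10 mol %), dppf Fe(C5H4PPh2)2 (20 mol %), KOAc, CO (1 atm), DMSO, 60 °C; then H2O
Reagents that add atoms: carbon monoxide, [C-]#[O+]; water, O
Why: Palladium-catalysed hydroxycarbonylation (oxidative addition of the enol triflate to zerovalent palladium, CO insertion, capture by acetate, hydrolysis) introduces C11 at the carboxylic acid level.

Step 10
Reactants: 14 conjugated acid
Product: 16 β,γ-unsaturated acid (8(17)-exo-methylene, 9α-H, 9β-CO2H), via dilithium dienediolate 15 (not isolated)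
Conditions: LiN(i-Pr)2 (2.5 equiv), THF/DMPU, −78 → 0 °C; AcOH, THF, −78 °C
Reagents that add atoms: none
Why: Deconjugative protonation, in which the lithium carboxylate directs the amide base to the syn γ-methyl group (C17) and kinetic α-protonation of the dienediolate at C9 occurs anti to the axial 10β-methyl, giving the exocyclic alkene with 9α-H.

Step 11
Reactants: 16 β,γ-unsaturated acid
Product: 18 C11 alcohol (9β-CH2OH), via isobutyl carbonic anhydride 17 (not isolated)
Conditions: i-BuOCOCl, N-methylmorpholine, THF, −15 °C; NaBH4, H2O, 0 °C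
Reagents that add atoms: none
Why: Mixed-anhydride activation followed by borohydride reduction converts only the free acid to the primary alcohol, because NaBH4 does not reduce the hindered ester at C4.

Step 12
Reactants: 18 alcohol
Product: 19 iodo ester (9β-CH2I, 8(17)-ene, 4α-CO2CH2CH2SiMe3)
Conditions: I2, PPh3, imidazole, CH2Cl2, 0 °C → rt
Reagents that add atoms: iodine, II
Why: Appel-type iodination proceeds by SN2 displacement of the alkoxyphosphonium ion at the primary carbon without touching the exocyclic alkene.

Step 13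
Reactants: 20 prop-2-yn-1-ol
Product: 22 (E)-3-iodo-2-methylprop-2-en-1-ol, via alkenylalane of propargyl alcohol 21 (not isolated)
Conditions: Me3Al (3 equiv), Cp2ZrCl2 (0.25 equiv), CH2Cl2, 0 °C → rt; I2, THF, −30 °C
Reagents that add atoms: trimethylaluminium, C[Al](C)C; iodine, II
Why: Zirconium-catalysed carboalumination adds CH3 and Al syn across the alkyne with CH3 on the internal carbon, and iodinolysis with retention gives the (E)-iodoalkene.

Step 14
Reactants: 22 iodo allylic alcohol
Product: 23 (E)-3-iodo-2-methylprop-2-enal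
Conditions: MnO2, CH2Cl2, rt
Reagents that add atoms: none
Why: Manganese dioxide oxidises the allylic alcohol to the enal selectively and without isomerising the alkene.

Step 15
Reactants: 23 iodo enal
Product: 24 (E)-1-iodo-2-methylbuta-1,3-diene
Conditions: Ph3PCH3Br, KN(SiMe3)2, THF, −78 → 0 °C (product kept in solution)
Reagents that add atoms: methyltriphenylphosphonium bromide, C[P+](c1ccccc1)(c1ccccc1)c1ccccc1.[Br-]
Why: Wittig methylenation of the aldehyde with the non-stabilised ylide gives the terminal diene and leaves the (E)-iodoalkene unchanged.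

Step 16
Reactants: 19 iodo ester; 24 (E)-1-iodo-2-methylbuta-1,3-diene
Product: 26 2-(trimethylsilyl)ethyl (12E)-labda-8(17),12,14-trien-18-oate (4β-CH3, 5α-H, 9α-H, 10β-CH3), via alkylzinc iodide of the ester 25 (not isolated)
Conditions: Zn dust, LiCl, THF, 40 °C; then 24, PdCl2(dppf) (5 mol %), THF, rt
Reagents that add atoms: none
Why: Zinc insertion into the primary C–I bond tolerates the ester, and the Negishi sp3–sp2 coupling retains the (E) geometry of the alkenyl iodide, the bidentate ligand disfavouring β-hydride elimination.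

Step 17
Reactants: 26 triene ester; 27 methyl vinyl ketone
Product: 28 cyclohexenyl methyl ketone (1′S,6′S; 1′-CH2 of the decalin and 6′-acetyl cis; 2′-CH3, 2′,3′-alkene)
Conditions: (R)-3,3-diphenyl-1-(2-methylphenyl)tetrahydro-1H,3H-pyrrolo[1,2-c][1,3,2]oxazaborole (20 mol %) activated with Tf2NH, 27 (3 equiv), CH2Cl2, −78 → −40 °C
Reagents that add atoms: none
Why: In this chiral-Lewis-acid-catalysed Diels–Alder reaction the protonated oxazaborolidine should hold the s-trans enone over one of its phenyl groups so that the diene adds to the Re face of the enone α-carbon, the endo transition state with the (E)-diene gives the cis 1′,6′ relationship, and bonding of the enone β-carbon to the unhindered terminus C15 places the acetyl-bearing carbon on C12.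

Step 18
Reactants: 28 methyl ketone
Product: 30 terminal alkyne (6′-ethynyl), via enol diethyl phosphate 29 (not isolated)
Conditions: LiN(i-Pr)2 (1.1 equiv), THF, −78 °C; ClP(O)(OEt)2; LiN(i-Pr)2 (2.5 equiv), −78 °C → rt
Reagents that add atoms: none
Why: Kinetic enolisation at the methyl group, O-phosphorylation and base-induced elimination of the terminal enol phosphate give the alkyne, and because the C6′ methine is not enolised the cis arrangement is kept.

Step 19
Reactants: 30 alkyne
Product: 32 (E)-alkenyl iodide (6′-C(CH3)=CHI), via alkenyldimethylalane 31 (not isolated)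
Conditions: Me3Al (3 equiv), Cp2ZrCl2 (0.3 equiv), CH2Cl2, 0 °C → rt; I2, THF, −30 °C
Reagents that add atoms: trimethylaluminium, C[Al](C)C; iodine, II
Why: Zirconium-catalysed carboalumination of the terminal alkyne (syn, CH3 to the internal carbon; the other alkenes are far less reactive) and iodinolysis with retention set the (E)-trisubstituted alkene.

Step 20
Reactants: 19 iodo ester
Product: 33 iodo alcohol (9β-CH2I, 4α-CH2OH, 8(17)-ene)
Conditions: i-Bu2AlH (3 equiv), CH2Cl2, −78 → 0 °C
Reagents that add atoms: none
Why: Hydride reduction of the ester to the primary alcohol, the primary iodide and the alkene being inert to the aluminium hydride at this temperature.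

Step 21
Reactants: 33 iodo alcohol
Product: 34 iodo silyl ether (4α-CH2OSiMe2t-Bu)
Conditions: t-BuMe2SiOTf, 2,6-lutidine, CH2Cl2, −78 → 0 °C
Reagents that add atoms: tert-butyldimethylsilyl trifluoromethanesulfonate, CC(C)(C)[Si](C)(C)OS(=O)(=O)C(F)(F)F
Why: The silyl triflate silylates the hindered neopentyl alcohol rapidly under non-nucleophilic base.

Step 22
Reactants: 34 iodo silyl ether; 32 (E)-alkenyl iodide
Product: 36 protected dimer (A-half 2-(trimethylsilyl)ethyl ester, alcohol half silyl ether, 12″E), via alkylzinc iodide of the silyl ether 35 (not isolated)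
Conditions: Zn dust, LiCl, THF, 40 °C; then 32, PdCl2(dppf) (5 mol %), THF, 40 °C
Reagents that add atoms: none
Why: A second Negishi sp3–sp2 coupling forms the C11″–C12″ bond with retention of the (E)-alkene geometry and tolerates ester, silyl ether and the other alkenes.

Step 23
Reactants: 36 protected dimer
Product: 37 CNP0316988.1
Conditions: Bu4NF (excess), THF, rt → 40 °C; aqueous citric acid work-up
Reagents that add atoms: none
Why: Fluoride cleaves the silyl ether and fragments the 2-(trimethylsilyl)ethyl ester by β-elimination, a mode of ester cleavage that does not require attack at the hindered C4 carbonyl.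

**Compound list**

1 | (R)-(−)-carvone | O=C1C(C)=CC[C@@H](C(C)=C)C1 | starting material
2 | lithium dienolate of carvone | [Li]OC1=C[C@H](C(C)=C)CC=C1C | intermediate
3 | (5R,6S)-2,6-dimethyl-5-(prop-1-en-2-yl)cyclohex-2-en-1-one | O=C1C(C)=CC[C@@H](C(C)=C)[C@@H]1C | intermediate
4 | 5-iodopent-1-ene | C=CCCCI | starting material
5 | lithium dienolate of 6-methylcarvone | [Li]OC1=C(C)[C@H](C(C)=C)CC=C1C | intermediate
6 | (5S,6S)-2,6-dimethyl-6-(pent-4-en-1-yl)-5-(prop-1-en-2-yl)cyclohex-2-en-1-one | O=C1C(C)=CC[C@@H](C(C)=C)[C@]1(C)CCCC=C | intermediate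
7 | trans-fused bicyclo[5.4.0]undecadienone (C9=O, C7=C8, Ca=C4; 10β-CH3, 5α-H) | O=C1C(C)=CC[C@H]2C(C)=CCCC[C@]12C | intermediate
8 | 4α,Caα-epoxide of 7 | O=C1C(C)=CC[C@H]2[C@]3(C)O[C@@H]3CCC[C@]12C | intermediate
9 | keto aldehyde (4β-CH3, 4α-CHO, 5α-H, 10β-CH3, C9=O, C7=C8) | O=C1C(C)=CC[C@@H]2[C@]1(C)CCC[C@@]2(C)C=O | intermediate
10 | keto acid (4α-CO2H) | O=C1C(C)=CC[C@@H]2[C@]1(C)CCC[C@@]2(C)C(=O)O | intermediate
11 | 2-(trimethylsilyl)ethyl keto ester | O=C1C(C)=CC[C@@H]2[C@]1(C)CCC[C@@]2(C)C(=O)OCC[Si](C)(C)C | intermediate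
12 | lithium enolate C9(OLi)=C8 | [Li]OC1=C(C)CC[C@@H]2[C@]1(C)CCC[C@@]2(C)C(=O)OCC[Si](C)(C)C | intermediate
13 | enol triflate C9(OTf)=C8(CH3) | O=S(=O)(OC1=C(C)CC[C@@H]2[C@]1(C)CCC[C@@]2(C)C(=O)OCC[Si](C)(C)C)C(F)(F)F | intermediate
14 | α,β-unsaturated C11 acid | OC(=O)C1=C(C)CC[C@@H]2[C@]1(C)CCC[C@@]2(C)C(=O)OCC[Si](C)(C)C | intermediate
15 | dilithium dienediolate | [Li]OC(O[Li])=C1C(=C)CC[C@@H]2[C@]1(C)CCC[C@@]2(C)C(=O)OCC[Si](C)(C)C | intermediate
16 | β,γ-unsaturated acid (8(17)-ene, 9α-H, 9β-CO2H) | C=C1CC[C@@H]2[C@](C)(CCC[C@@]2(C)C(=O)OCC[Si](C)(C)C)[C@H]1C(=O)O | intermediate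
17 | isobutyl carbonic anhydride of 16 | C=C1CC[C@@H]2[C@](C)(CCC[C@@]2(C)C(=O)OCC[Si](C)(C)C)[C@H]1C(=O)OC(=O)OCC(C)C | intermediate
18 | C11 alcohol (9β-CH2OH) | C=C1CC[C@@H]2[C@](C)(CCC[C@@]2(C)C(=O)OCC[Si](C)(C)C)[C@H]1CO | intermediate
19 | iodo ester (9β-CH2I) | C=C1CC[C@@H]2[C@](C)(CCC[C@@]2(C)C(=O)OCC[Si](C)(C)C)[C@H]1CI | intermediate
20 | prop-2-yn-1-ol | C#CCO | starting material
21 | (E)-alkenylalane of the aluminium alkoxide | C[Al](C)/C=C(\C)CO[Al](C)C | intermediate
22 | (E)-3-iodo-2-methylprop-2-en-1-ol | OC/C(C)=C/I | intermediate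
23 | (E)-3-iodo-2-methylprop-2-enal | O=C/C(C)=C/I | intermediate
24 | (E)-1-iodo-2-methylbuta-1,3-diene | C=C/C(C)=C/I | intermediate
25 | alkylzinc iodide of 19 | C=C1CC[C@@H]2[C@](C)(CCC[C@@]2(C)C(=O)OCC[Si](C)(C)C)[C@H]1C[Zn]I | intermediate
26 | 2-(trimethylsilyl)ethyl (12E)-labda-8(17),12,14-trien-18-oate | C=C1CC[C@@H]2[C@](C)(CCC[C@@]2(C)C(=O)OCC[Si](C)(C)C)[C@H]1C/C=C(\C)C=C | intermediate
27 | methyl vinyl ketone | CC(=O)C=C | starting material
28 | (1′S,6′S)-cyclohexenyl methyl ketone | C=C1CC[C@@H]2[C@](C)(CCC[C@@]2(C)C(=O)OCC[Si](C)(C)C)[C@H]1C[C@@H]1C(C)=CCC[C@@H]1C(C)=O | intermediate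
29 | enol diethyl phosphate of 28 | C=C1CC[C@@H]2[C@](C)(CCC[C@@]2(C)C(=O)OCC[Si](C)(C)C)[C@H]1C[C@@H]1C(C)=CCC[C@@H]1C(=C)OP(=O)(OCC)OCC | intermediate
30 | 6′-ethynyl compound | C=C1CC[C@@H]2[C@](C)(CCC[C@@]2(C)C(=O)OCC[Si](C)(C)C)[C@H]1C[C@@H]1C(C)=CCC[C@@H]1C#C | intermediate
31 | (E)-alkenyldimethylalane | C=C1CC[C@@H]2[C@](C)(CCC[C@@]2(C)C(=O)OCC[Si](C)(C)C)[C@H]1C[C@@H]1C(C)=CCC[C@@H]1/C(C)=C/[Al](C)C | intermediate
32 | (E)-alkenyl iodide | C=C1CC[C@@H]2[C@](C)(CCC[C@@]2(C)C(=O)OCC[Si](C)(C)C)[C@H]1C[C@@H]1C(C)=CCC[C@@H]1/C(C)=C/I | intermediate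
33 | iodo alcohol (4α-CH2OH, 9β-CH2I) | C=C1CC[C@@H]2[C@](C)(CCC[C@@]2(C)CO)[C@H]1CI | intermediate
34 | iodo tert-butyldimethylsilyl ether | C=C1CC[C@@H]2[C@](C)(CCC[C@@]2(C)CO[Si](C)(C)C(C)(C)C)[C@H]1CI | intermediate
35 | alkylzinc iodide of 34 | C=C1CC[C@@H]2[C@](C)(CCC[C@@]2(C)CO[Si](C)(C)C(C)(C)C)[C@H]1C[Zn]I | intermediate
36 | protected dimer | C=C1CC[C@@H]2[C@](C)(CCC[C@@]2(C)C(=O)OCC[Si](C)(C)C)[C@H]1C[C@@H]1C(C)=CCC[C@@H]1/C(C)=C/C[C@H]1C(=C)CC[C@H]2[C@](C)(CO[Si](C)(C)C(C)(C)C)CCC[C@]12C | intermediate
37 | CNP0316988.1 | C=C1CC[C@@H]2[C@](C)(CCC[C@@]2(C)C(=O)O)[C@H]1C[C@@H]1C(C)=CCC[C@@H]1/C(C)=C/C[C@H]1C(=C)CC[C@H]2[C@](C)(CO)CCC[C@]12C | target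

**Step count.** Total: 23 steps. Longest linear sequence: 18 steps (steps 1–12, 16–19, 22, 23).

**Steps most likely to fail**

Step 5. Hydride shift from Ca or proton loss may compete with migration of the ring bond, so that the contraction is incomplete. The fallback is a Favorskii ring contraction, which reaches the same C4 centre through a cyclopropanone instead of a cation. It sets out from 7: oxidation of the trisubstituted alkene with CrO2Cl2 in acetone at −78 °C should give the α-chloro ketone F1 (chlorine on C4 on the α face, carbonyl on Ca). Sodium 2-(trimethylsilyl)ethoxide in Et2O should then let the C3 enolate displace chloride with inversion, and alkoxide opening of the cyclopropanone towards the less substituted carbanion gives ester 11, where the route is rejoined.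

Step 17. Bonding to the wrong diene terminus, addition to the wrong face (the catalyst's sense of induction is inferred from a model) or exo approach would give regio- or stereoisomeric cyclohexenes. The fallback replaces catalyst control by a chelating chiral auxiliary. It sets out from 26: (R)-3-acryloyl-4-benzyloxazolidin-2-one F2 (from (R)-4-benzyloxazolidin-2-one, n-BuLi and acryloyl chloride) and Et2AlCl in CH2Cl2 at −78 °C should give the endo imide adduct F3, the benzyl group shielding the Si face of the dienophile α-carbon. Me3Al with MeNHOMe·HCl converts it to the Weinreb amide F4, and MeMgBr in THF at 0 °C gives ketone 28, where the route is rejoined.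

Step 4. Poor or reversed facial selectivity in the epoxidation of the flexible cycloheptene would carry the wrong configuration into C4. The fallback delivers the oxygen through a bromohydrin, that is, to the face opposite the one the electrophile attacks. It sets out from 7: NBS in aqueous DME should give the trans bromohydrin F5 (bromine on Ca, tertiary α-hydroxyl on C4), and K2CO3 in MeOH closes it with inversion at Ca to epoxide 8, where the route is rejoined.

**Further compounds**

F1 | step 5 | 4α-chloro-4β-methyl seven-membered-ring ketone (carbonyl on Ca) | O=C1C(C)=CC[C@H]2[C@](C)(Cl)C(=O)CCC[C@]12C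
F2 | step 17 | (R)-3-acryloyl-4-benzyloxazolidin-2-one | C=CC(=O)N1[C@H](Cc2ccccc2)COC1=O
F3 | step 17 | (1′S,6′S) Diels–Alder imide adduct | C=C1CC[C@@H]2[C@](C)(CCC[C@@]2(C)C(=O)OCC[Si](C)(C)C)[C@H]1C[C@@H]1C(C)=CCC[C@@H]1C(=O)N1[C@H](Cc2ccccc2)COC1=O
F4 | step 17 | Weinreb amide | C=C1CC[C@@H]2[C@](C)(CCC[C@@]2(C)C(=O)OCC[Si](C)(C)C)[C@H]1C[C@@H]1C(C)=CCC[C@@H]1C(=O)N(C)OC
F5 | step 4 | trans bromohydrin (4α-OH, Caβ-Br) | O=C1C(C)=CC[C@H]2[C@](C)(O)[C@@H](Br)CCC[C@]12C
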